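Rings A and C are 2-butanoyl-4,4-dimethylcyclohexane-1,3,5-triones. In each, the acyl-bearing carbon C2 is bonded to the enol carbon C3 beside the CMe2 carbon C4, which is the connectivity of a folded 2,2-dimethyl-3,5,7-trioxodecanoate. Cutting C2–C3 in both rings leaves the tri-O-benzyl butyrophenone core (ring B) with two open tetracarbonyl methyl ester arms already attached through the bridge CH2 groups. One exposure to NaOMe closes both rings by a double Claisen cyclisation. Until then the butanoylacetyl end of each arm is carried as a 3-propylisoxazole, so each arm has a single acidic CH2 when the bridges are made.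

Key step: step 10

Remark: the target has no stereocentre and is drawn as one of several equivalent enol tautomers; polycarbonyl intermediates are drawn in keto form although they will be enol mixtures, and the two methine centres of 15–17 are epimerisable and disappear in step 10.

Step 1
Reactants: 1 phloroglucinol
Product: 3 2,4,6-trihydroxybenzene-1,3-dicarbaldehyde, via bis(iminium) dichloride 2 (not isolated)
Conditions: POCl3 (2.3 equiv), DMF (2.5 equiv), dioxane, 0 °C → rt; then ice water
Reagents that add atoms: N,N-dimethylformamide CN(C)C=O (formyl carbons); water O (aldehyde oxygens)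
Why: In this Vilsmeier–Haack formylation the chloroiminium ion attacks the very electron-rich ring twice, the two iminium groups of 2 switch off the last position, and water then hydrolyses 2 to the dialdehyde.

Step 2
Reactants: 3 2,4,6-trihydroxybenzene-1,3-dicarbaldehyde; 4 butanoyl chloride
Product: 5 5-butanoyl-2,4,6-trihydroxybenzene-1,3-dicarbaldehyde
Conditions: AlCl3 (4 equiv), PhNO2, 60 °C; ice/aq. HCl
Reagents that add atoms: none
Why: Friedel–Crafts acylation (direct, or by O-acylation and Fries shift) can only occur at the single free ring carbon, which three hydroxyl groups keep nucleophilic enough, as the ready formation of triacylphloroglucinols shows.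

Step 3
Reactants: 5 5-butanoyl-2,4,6-trihydroxybenzene-1,3-dicarbaldehyde
Product: 6 2,4,6-tris(benzyloxy)-5-butanoylbenzene-1,3-dicarbaldehyde
Conditions: BnBr (4 equiv), K2CO3 (5 equiv), Bu4NI (cat.), DMF, 60 °C
Reagents that add atoms: benzyl bromide BrCc1ccccc1
Why: In this Williamson etherification every ring carbon is substituted and belongs to a weakly nucleophilic tricarbonyl-type anion, so alkylation should take place on the phenoxide oxygens once the polar aprotic medium has broken the chelates.

Step 4
Reactants: 6 2,4,6-tris(benzyloxy)-5-butanoylbenzene-1,3-dicarbaldehyde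
Product: 7 1-[2,4,6-tris(benzyloxy)-3,5-bis(hydroxymethyl)phenyl]butan-1-one
Conditions: NaBH4 (1.0 equiv), THF/MeOH, −10 → 0 °C; aq. work-up
Reagents that add atoms: none
Why: This borohydride reduction is chemoselective because the aldehydes react far faster than the aryl propyl ketone, which is twisted out of conjugation and screened by two ortho benzyloxy groups.

Step 5
Reactants: 7 1-[2,4,6-tris(benzyloxy)-3,5-bis(hydroxymethyl)phenyl]butan-1-one
Product: 8 1-[2,4,6-tris(benzyloxy)-3,5-bis(bromomethyl)phenyl]butan-1-one
Conditions: CBr4 (2.6 equiv), PPh3 (2.6 equiv), CH2Cl2, 0 °C; used promptly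
Reagents that add atoms: tetrabromomethane BrC(Br)(Br)Br
Why: The Appel reaction converts the electron-rich benzylic alcohols into bromides under neutral conditions that spare the benzyl ethers, and the fully substituted ring cannot alkylate itself.

Step 6
Reactants: 9 1-nitrobutane; 10 propyne
Product: 12 5-methyl-3-propylisoxazole, via butanenitrile oxide 11 (not isolated)
Conditions: PhNCO (2.1 equiv), Et3N (0.1 equiv), propyne (5 equiv), toluene, sealed vessel, rt → 60 °C
Reagents that add atoms: none
Why: Mukaiyama–Hoshino dehydration of the primary nitroalkane releases nitrile oxide 11 slowly, and its 1,3-dipolar cycloaddition to a terminal alkyne places the alkyne substituent at C5.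

Step 7
Reactants: 12 5-methyl-3-propylisoxazole; 13 dimethyl 2,2-dimethylmalonate
Product: 14 methyl 2,2-dimethyl-3-oxo-4-(3-propylisoxazol-5-yl)butanoate
Conditions: LiN(i-Pr)2 (2.1 equiv), THF, −78 °C; 13 (1.5 equiv), −78 → −30 °C; cold 1 M HCl
Reagents that add atoms: none
Why: Lateral lithiation of a 3,5-dialkylisoxazole takes place at the C5 methyl group, and the crossed Claisen acylation by the non-enolisable diester stops at the ketone because the second equivalent of base stores it as its enolate.

Step 8
Reactants: 8 1-[2,4,6-tris(benzyloxy)-3,5-bis(bromomethyl)phenyl]butan-1-one; 14 methyl 2,2-dimethyl-3-oxo-4-(3-propylisoxazol-5-yl)butanoate (2.2 equiv)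
Product: 15 core ketone with two isoxazolyl keto ester arms (diastereomer mixture)
Conditions: NaH (2.2 equiv), THF/DMF 5:1, 0 °C; then 8, 0 °C → rt
Reagents that add atoms: none
Why: This is a twofold SN2 C-alkylation of a soft enolate, stabilised by ketone and isoxazole, with primary benzylic bromides; 14 has only this one acidic CH2, and the two new methine centres form without control and stay epimerisable, which is harmless because both become sp2 in step 10.

Step 9
Reactants: 15 core ketone with two isoxazolyl keto ester arms
Product: 17 core ketone with two open tetracarbonyl methyl ester arms (diastereomer mixture), via bis(enaminone) 16 (not isolated)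
Conditions: Mo(CO)6 (2.2 equiv), MeCN/H2O 15:1, 65 °C; filter (Celite), concentrate; 1 M aq. HCl/THF, 0 °C → rt; used crude
Reagents that add atoms: water O
Why: Reductive N–O cleavage of isoxazoles with Mo(CO)6 gives the Z-enaminones without touching benzyl ethers, ketones or esters, and immediate hydrolysis of these vinylogous amides in dilute acid, together with the neopentyl-type shielding of the ketone beside CMe2, should outrun condensation of the NH2 group with that ketone.

Step 10
Reactants: 17 core ketone with two open tetracarbonyl methyl ester arms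
Product: 18 target as its ring B tri-O-benzyl ether
Conditions: NaOMe (10 equiv), MeOH/THF 3:1, 0.02 M, rt → 55 °C; then cold 1 M HCl to pH 2–3
Reagents that add atoms: none
Why: Excess methoxide turns each arm into the polyenolate of its 1,3,5-triketone, chain carbon C6 (the CH2 between the butanoyl and chain ketones, future ring C2) adds to the ester carbonyl C1 beside CMe2 (future ring C3), and loss of methoxide gives the 2-acyltrione, whose immediate deprotonation to the vinylogous acid anion pulls the reversible condensation to the product side. The closest known reactions are the Claisen (Dieckmann-type) cyclisation of 2,2-dialkyl-3,5-dioxo esters to filicinic and syncarpic acids and the phloroglucinol-type folding of 3,5,7-trioxo esters. Rings A and C each close in a 6-(enolexo)-exo-trig mode, assisted by the gem-dimethyl effect and by the non-chelating, protic medium, which lets the chain leave the chelated enolate shape. No stereocentre is created, and the two labile methine carbons of 17 become sp2 ring carbons. C-acylation has to beat aldol folding, enol lactone formation and retro-Claisen cleavage: the quaternary chain C2 removes the nucleophile of the resorcinol-type aldol mode, O-acylation is reversible in methanol (and exchange at a methyl ester is degenerate), and the ketone beside CMe2 is hidden inside the enolate of the benzyl-substituted 1,3-diketone. The benzyl ethers on ring B rule out quinone methide formation, so the bridges cannot migrate in base.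

Step 11
Reactants: 18 target as its ring B tri-O-benzyl ether
Product: 19 target (CNP0287270.0)
Conditions: H2 (1 atm), 10% palladium on carbon (Pd/C), EtOAc, rt
Reagents that add atoms: none
Why: Catalytic hydrogenolysis removes the three aryl benzyl ethers while the tetrasubstituted enols, the chelated aryl ketone and the CH2 bridges are inert at 1 atm, and the neutral medium avoids base-induced exchange of the bridges.

Compound list
1 | phloroglucinol | Oc1cc(O)cc(O)c1 | starting material
2 | bis(dimethyliminium) salt of 3, drawn as the dichloride (not isolated) | C[N+](C)=Cc1c(O)cc(O)c(C=[N+](C)C)c1O.[Cl-].[Cl-] | intermediate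
3 | 2,4,6-trihydroxybenzene-1,3-dicarbaldehyde | O=Cc1c(O)cc(O)c(C=O)c1O | intermediate
4 | butanoyl chloride | CCCC(=O)Cl | starting material
5 | 5-butanoyl-2,4,6-trihydroxybenzene-1,3-dicarbaldehyde | CCCC(=O)c1c(O)c(C=O)c(O)c(C=O)c1O | intermediate
6 | 2,4,6-tris(benzyloxy)-5-butanoylbenzene-1,3-dicarbaldehyde | CCCC(=O)c1c(OCc2ccccc2)c(C=O)c(OCc2ccccc2)c(C=O)c1OCc1ccccc1 | intermediate
7 | 1-[2,4,6-tris(benzyloxy)-3,5-bis(hydroxymethyl)phenyl]butan-1-one | CCCC(=O)c1c(OCc2ccccc2)c(CO)c(OCc2ccccc2)c(CO)c1OCc1ccccc1 | intermediate
8 | 1-[2,4,6-tris(benzyloxy)-3,5-bis(bromomethyl)phenyl]butan-1-one | CCCC(=O)c1c(OCc2ccccc2)c(CBr)c(OCc2ccccc2)c(CBr)c1OCc1ccccc1 | intermediate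
9 | 1-nitrobutane | CCCC[N+](=O)[O-] | starting material
10 | propyne | CC#C | starting material
11 | butanenitrile oxide (not isolated) | CCCC#[N+][O-] | intermediate
12 | 5-methyl-3-propylisoxazole | CCCc1cc(C)on1 | intermediate
13 | dimethyl 2,2-dimethylmalonate | COC(=O)C(C)(C)C(=O)OC | starting material
14 | methyl 2,2-dimethyl-3-oxo-4-(3-propylisoxazol-5-yl)butanoate | CCCc1cc(CC(=O)C(C)(C)C(=O)OC)on1 | intermediate
15 | 8 with each CH2Br replaced by CH2–CH(3-propylisoxazol-5-yl)–C(=O)–CMe2–CO2Me; two epimerisable centres, mixture | CCCC(=O)c1c(OCc2ccccc2)c(CC(c2cc(CCC)no2)C(=O)C(C)(C)C(=O)OC)c(OCc2ccccc2)c(CC(c2cc(CCC)no2)C(=O)C(C)(C)C(=O)OC)c1OCc1ccccc1 | intermediate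
16 | bis[(Z)-enaminone] from N–O cleavage of 15 (not isolated); methine centres as mixture | CCCC(=O)c1c(OCc2ccccc2)c(CC(C(=O)/C=C(\N)CCC)C(=O)C(C)(C)C(=O)OC)c(OCc2ccccc2)c(CC(C(=O)/C=C(\N)CCC)C(=O)C(C)(C)C(=O)OC)c1OCc1ccccc1 | intermediate
17 | tri-O-benzyl core ketone with two CH2–CH[C(=O)CH2C(=O)Pr][C(=O)CMe2CO2Me] arms; key-step precursor, diastereomer and tautomer mixture | CCCC(=O)c1c(OCc2ccccc2)c(CC(C(=O)CC(=O)CCC)C(=O)C(C)(C)C(=O)OC)c(OCc2ccccc2)c(CC(C(=O)CC(=O)CCC)C(=O)C(C)(C)C(=O)OC)c1OCc1ccccc1 | intermediate
18 | target as its ring B tri-O-benzyl ether; key-step product | CCCC(=O)C1=C(O)C(C)(C)C(O)=C(Cc2c(OCc3ccccc3)c(CC3=C(O)C(C)(C)C(O)=C(C(=O)CCC)C3=O)c(OCc3ccccc3)c(C(=O)CCC)c2OCc2ccccc2)C1=O | intermediate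
19 | CNP0287270.0: butyrylphloroglucinol (ring B) joined through two CH2 bridges to two butyrylfilicinic acid units (rings A and C); achiral | CCCC(=O)C1=C(O)C(C)(C)C(O)=C(Cc2c(O)c(CC3=C(O)C(C)(C)C(O)=C(C(=O)CCC)C3=O)c(O)c(C(=O)CCC)c2O)C1=O | target

Total step count: 11. Longest linear sequence: 9 steps (steps 1–5, then 8–11). The arm (steps 6–7) is made in parallel.

Steps most likely to fail

1. Step 10. Methoxide may cleave the arms by retro-Claisen attack at the ketone beside CMe2 before the hindered ester is reached, or closure may stop after one ring. The fallback sets out from 8 and returns at 18. It makes the outer rings closed and then attaches them.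
   - Phloroglucinol 1 is acylated with 4 (AlCl3, Friedel–Crafts) to 1-(2,4,6-trihydroxyphenyl)butan-1-one F1.
   - Dearomatising gem-dimethylation (MeI, NaOMe, MeOH) gives butyrylfilicinic acid F2.
   - The disodium salt of F2 (NaH, THF/DMF, 2.2 equiv) is C-alkylated at its free ring carbon C6 by dibromide 8, which gives 18 directly.

2. Step 9. The liberated amino group may condense with the ketone beside CMe2 (pyridone formation), or the acid used for hydrolysis may cyclodehydrate the triketone to a pyranone. The fallback sets out from 8 and 13 and returns at 17. It uses a nitrogen-free mask that is removed without acid.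
   - 1-Pentyne is lithiated (n-BuLi) and acylated with N-methoxy-N-methylacetamide to hept-3-yn-2-one F3.
   - Double conjugate addition of propane-1,3-dithiol (NaOMe cat., MeOH/CH2Cl2) gives 1-(2-propyl-1,3-dithian-2-yl)propan-2-one F4.
   - Kinetic deprotonation of the methyl group (LiN(i-Pr)2, 2.1 equiv) and acylation with 13 gives methyl 2,2-dimethyl-3,5-dioxo-6-(2-propyl-1,3-dithian-2-yl)hexanoate F5, which again has one strongly acidic CH2.
   - Alkylation with 8 (NaH) gives the bis(dithiane) core ketone F6.
   - Alkylative hydrolysis (MeI, CaCO3, aq. MeCN) frees both ketones to give 17.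

3. Step 8. The hindered enolate may react on oxygen, or the reaction may stall after the first substitution because of crowding around the central benzyloxy group. The fallback sets out from 6 and 14 and returns at 15. It replaces substitution by condensation and reduction, and it makes steps 4 and 5 unnecessary.
   - Twofold Knoevenagel condensation of dialdehyde 6 with 14 (piperidinium acetate, toluene, water separator) gives the bis(alkylidene) core ketone F7.
   - Conjugate reduction of F7 with Hantzsch ester (toluene, 80 °C) gives 15.

Further compounds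
F1 | step 10 | 1-(2,4,6-trihydroxyphenyl)butan-1-one | CCCC(=O)c1c(O)cc(O)cc1O
F2 | step 10 | butyrylfilicinic acid (2-butanoyl-3,5-dihydroxy-4,4-dimethylcyclohexa-2,5-dien-1-one) | CCCC(=O)C1=C(O)C(C)(C)C(O)=CC1=O
F3 | step 9 | hept-3-yn-2-one | CCCC#CC(C)=O
F4 | step 9 | 1-(2-propyl-1,3-dithian-2-yl)propan-2-one | CCCC1(CC(C)=O)SCCCS1
F5 | step 9 | methyl 2,2-dimethyl-3,5-dioxo-6-(2-propyl-1,3-dithian-2-yl)hexanoate | CCCC1(CC(=O)CC(=O)C(C)(C)C(=O)OC)SCCCS1
F6 | step 9 | bis(dithiane) core ketone (17 with each butanoyl ketone of the arms as its 1,3-dithiane; methine centres as mixture) | CCCC(=O)c1c(OCc2ccccc2)c(CC(C(=O)CC2(CCC)SCCCS2)C(=O)C(C)(C)C(=O)OC)c(OCc2ccccc2)c(CC(C(=O)CC2(CCC)SCCCS2)C(=O)C(C)(C)C(=O)OC)c1OCc1ccccc1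
F7 | step 8 | bis(alkylidene) core ketone (E/Z mixture, geometry lost on reduction) | CCCC(=O)c1c(OCc2ccccc2)c(C=C(c2cc(CCC)no2)C(=O)C(C)(C)C(=O)OC)c(OCc2ccccc2)c(C=C(c2cc(CCC)no2)C(=O)C(C)(C)C(=O)OC)c1OCc1ccccc1
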